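The route rests on disconnecting the saturated C14 bridge that links C6 of ring B (the trioxygenated ring) to ring A (the monophenolic ring) at its C5–C6 bond, counted from ring B. This bond lies among unsubstituted methylenes, far from both arenes, so an olefin made there leaves no trace after hydrogenation. Ring-closing olefin metathesis of an acyclic diaryl ether carrying a 1-hydroxyhex-5-enyl arm on ring B and a dec-9-enyl arm on ring A closes the 20-membered ring in one operation. The benzylic hydroxyl, left from chain attachment, is removed by hydrogenolysis together with the olefin.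

Key step: step 4

Assumption: the carbinol centre made in step 3 is racemic and the olefin made in step 4 is an E/Z mixture; both are erased in step 5, so neither is drawn with a stereodescriptor, and the target itself has no stereocentre.

Step 1
Reactants: 1 3-bromo-5-methoxyphenol; 2 deca-1,9-diene
Product: 4 3-(dec-9-en-1-yl)-5-methoxyphenol, via B-(dec-9-enyl)-9-BBN 3 (not isolated)
Conditions: 2 (3 equiv), 9-BBN, THF, 0 °C to rt; then 1, PdCl2(dppf) (5 mol%), aq. K3PO4, THF/DMF, 60 °C
Reagents that add atoms: none
Why: Anti-Markovnikov hydroboration of one vinyl group of the excess diene, then B-alkyl Suzuki–Miyaura coupling at the aryl C–Br bond, should transfer the primary alkyl group while the second vinyl group and the phenoxide stay inert.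

Step 2
Reactants: 4 3-(dec-9-en-1-yl)-5-methoxyphenol; 5 2-bromo-3,5-dimethoxybenzaldehyde
Product: 6 2-[3-(dec-9-en-1-yl)-5-methoxyphenoxy]-3,5-dimethoxybenzaldehyde
Conditions: CuI (10 mol%), picolinic acid (20 mol%), K3PO4, DMSO, 90 °C
Reagents that add atoms: none
Why: Ullmann-type copper-catalysed C–O coupling, in which the ortho formyl group activates the C–Br bond and the picolinic acid ligand suits ortho-substituted partners, should give the diaryl ether without touching the terminal olefin or the methyl ethers.

Step 3
Reactants: 6 2-[3-(dec-9-en-1-yl)-5-methoxyphenoxy]-3,5-dimethoxybenzaldehyde; 7 5-bromopent-1-ene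
Product: 9 rac-1-{2-[3-(dec-9-en-1-yl)-5-methoxyphenoxy]-3,5-dimethoxyphenyl}hex-5-en-1-ol, via pent-4-enylmagnesium bromide 8 (not isolated)
Conditions: 7, Mg, THF, rt to 40 °C; then 6, THF, −78 to 0 °C; aq. NH4Cl
Reagents that add atoms: none
Why: Grignard addition to the non-enolisable aryl aldehyde should give the secondary benzylic alcohol as a racemate, which is of no consequence because this carbon becomes a methylene in step 5.

Step 4
Reactants: 9 rac-1-{2-[3-(dec-9-en-1-yl)-5-methoxyphenoxy]-3,5-dimethoxyphenyl}hex-5-en-1-ol
Product: 10 macrocyclic alkenol (20-membered diaryl ether cyclophane; bridge numbered from ring B: hydroxyl at C1, double bond C5=C6; three O-methyl groups; E/Z mixture, racemic)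
Conditions: second-generation Grubbs catalyst (H2IMes)(PCy3)Cl2Ru=CHPh (10 mol%, two portions), 1,4-benzoquinone (20 mol%), CH2Cl2 (1 mM), 40 °C, argon sparge
Reagents that add atoms: none
Why: The ruthenium benzylidene exchanges onto one vinyl group, and the resulting alkylidene undergoes [2+2] cycloaddition with the other vinyl group followed by cycloreversion of the ruthenacyclobutane (Chauvin mechanism), joining the two internal vinyl carbons as bridge C5=C6 and expelling ethene, whose removal drives the closure. The closest known reaction type is macrocyclic ring-closing olefin metathesis of α,ω-dienes, which is established for flexible cyclophanes of this size. The single ring closed is the 20-membered ring (fourteen bridge carbons, two carbons of ring B, the ether oxygen, three carbons of ring A), formed end-to-end from two monosubstituted olefins at high dilution. No stereocentre is created; the olefin geometry is uncontrolled and need not be controlled, since step 5 saturates it and also removes the racemic carbinol centre. The step needs cyclisation to win over oligomerisation and needs the olefins not to migrate before closure; the substrate offers only two metathesis-active olefins, both terminal, unhindered and at least three methylenes from any functional group, and the bent ortho/meta diaryl ether holds both arms on the same side. High dilution and benzoquinone as a scavenger of ruthenium hydrides complete the control.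

Step 5
Reactants: 10 macrocyclic alkenol
Product: 11 tri-O-methyl ether of the target (saturated 20-membered diaryl ether cyclophane)
Conditions: H2 (3 atm), 10% Pd/C, EtOAc/AcOH, HClO4 (cat.), rt
Reagents that add atoms: none
Why: Heterogeneous catalytic hydrogenation should saturate the bridge olefin and acid-promoted benzylic C–O hydrogenolysis, helped by the ortho aryloxy donor on ring B, should turn the carbinol into a methylene, while the aryl methyl ethers and the diaryl ether are stable.

Step 6
Reactants: 11 tri-O-methyl ether of the target
Product: 12 target cyclophane triol (CNP0173380.0)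
Conditions: BBr3 (6 equiv), CH2Cl2, −78 °C to rt; then H2O
Reagents that add atoms: none
Why: Lewis acid-mediated ether cleavage by BBr3 (bromide attack on the O-methyl carbon of the borane adduct) should free the three phenols, the diaryl ether being inert because neither of its carbons can undergo SN2 displacement.

Compound list
1 | 3-bromo-5-methoxyphenol | COc1cc(O)cc(Br)c1 | starting material
2 | deca-1,9-diene | C=CCCCCCCC=C | starting material
3 | 9-(dec-9-en-1-yl)-9-borabicyclo[3.3.1]nonane | C=CCCCCCCCCB1C2CCCC1CCC2 | intermediate
4 | 3-(dec-9-en-1-yl)-5-methoxyphenol | COc1cc(O)cc(CCCCCCCCC=C)c1 | intermediate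
5 | 2-bromo-3,5-dimethoxybenzaldehyde | COc1cc(C=O)c(Br)c(OC)c1 | starting material
6 | 2-[3-(dec-9-en-1-yl)-5-methoxyphenoxy]-3,5-dimethoxybenzaldehyde | COc1cc(C=O)c(Oc2cc(OC)cc(CCCCCCCCC=C)c2)c(OC)c1 | intermediate
7 | 5-bromopent-1-ene | C=CCCCBr | starting material
8 | pent-4-en-1-ylmagnesium bromide | C=CCCC[Mg]Br | intermediate
9 | rac-1-{2-[3-(dec-9-en-1-yl)-5-methoxyphenoxy]-3,5-dimethoxyphenyl}hex-5-en-1-ol | COc1cc(C(O)CCCC=C)c(Oc2cc(OC)cc(CCCCCCCCC=C)c2)c(OC)c1 | intermediate
10 | macrocyclic alkenol (bridge C1 hydroxyl, bridge C5=C6 olefin, tri-O-methyl, E/Z mixture, racemic) | OC1CCCC=CCCCCCCCCc2cc(OC)cc(c2)Oc2c(OC)cc(OC)cc21 | intermediate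
11 | tri-O-methyl ether of the target | COc1cc2cc(c1)Oc1c(OC)cc(OC)cc1CCCCCCCCCCCCCC2 | intermediate
12 | target cyclophane triol (CNP0173380.0) | Oc1cc2cc(c1)Oc1c(O)cc(O)cc1CCCCCCCCCCCCCC2 | target

Total step count: 6
Longest linear sequence: 6 steps (1 → 4 → 6 → 9 → 10 → 11 → 12)

Steps most likely to fail

Step 2. The bromide is flanked by a formyl and a methoxy group, so C–O bond formation may be slow and be overtaken by protodebromination or by base-induced degradation of the aldehyde. The fallback reverses the polarity of the coupling so that the hindered partner is the phenol. It sets out from 2: hydroboration as in step 1 to borane 3, then B-alkyl Suzuki coupling with an excess of commercial 1,3-dibromo-5-methoxybenzene (PdCl2(dppf), aq. K3PO4, THF, 60 °C), should give 1-bromo-3-(dec-9-en-1-yl)-5-methoxybenzene F1. Copper-catalysed etherification of this unhindered bromide with commercial 2-hydroxy-3,5-dimethoxybenzaldehyde (CuI, picolinic acid, K3PO4, DMSO, 100 °C) should then return to the route at 6.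

Step 5. The olefin may be saturated while C–O hydrogenolysis at the benzylic carbinol stalls, and forcing the conditions risks partial arene reduction. The fallback separates the two events and removes the oxygen by ionic reduction. It sets out from 10: neutral hydrogenation (H2, Pd/C, EtOAc, rt) should give the saturated macrocyclic alcohol F2. Treatment with Et3SiH and BF3·OEt2 (CH2Cl2, 0 °C) should ionise the carbinol to the benzylic cation, which is stabilised by the ortho aryloxy group, and hydride transfer should return to the route at 11.

Step 4. Intermolecular metathesis may outrun ring closure and give oligomers, or olefin migration before closure may give ring-contracted homologues. The fallback forms the same C5=C6 bond by carbonyl coupling and sets out from 9. Silylation (Et3SiCl, imidazole, CH2Cl2) should give the triethylsilyl ether F3, which prevents lactol formation later. Cleavage of both vinyl groups (OsO4 cat., NaIO4, 2,6-lutidine, dioxane/H2O) should give the dialdehyde F4, whose two formyl carbons are the two bridge atoms to be joined. Intramolecular McMurry coupling (TiCl3(DME)1.5, Zn–Cu couple, DME, reflux, slow addition) should close the 20-membered ring as the macrocyclic olefin silyl ether F5. Under the acidic hydrogenation of step 5 the silyl ether is cleaved and the carbinol is hydrogenolysed, so the route is rejoined at 11.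

Further compounds
F1 | step 2 | 1-bromo-3-(dec-9-en-1-yl)-5-methoxybenzene | COc1cc(Br)cc(CCCCCCCCC=C)c1
F2 | step 5 | saturated macrocyclic alcohol (bridge C1 hydroxyl, tri-O-methyl, racemic) | OC1CCCCCCCCCCCCCc2cc(OC)cc(c2)Oc2c(OC)cc(OC)cc21
F3 | step 4 | triethylsilyl ether of 9 | COc1cc(C(O[Si](CC)(CC)CC)CCCC=C)c(Oc2cc(OC)cc(CCCCCCCCC=C)c2)c(OC)c1
F4 | step 4 | dialdehyde from cleavage of both vinyl groups of F3 | COc1cc(C(O[Si](CC)(CC)CC)CCCC=O)c(Oc2cc(OC)cc(CCCCCCCCC=O)c2)c(OC)c1
F5 | step 4 | triethylsilyl ether of macrocyclic alkenol 10 (E/Z mixture) | CC[Si](CC)(CC)OC1CCCC=CCCCCCCCCc2cc(OC)cc(c2)Oc2c(OC)cc(OC)cc21
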